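**Plan**

Germacrane numbering is used. Ring A is the carbocycle C1–C10 and ring B is the butenolide O6–C6–C7=C11–C12. C13 is the CH2OH on C11, and C14 and C15 are the methyl groups on C10 and C4.
- **Cuts:** first the two oxirane C–O pairs (back to the 1(10)E,4E-diene), the O8 acyl group and the O13 silyl group. Then C1–C2 (opens ring A), C10–C14 and C8–C9. Then C7–C8, C11–C12 and C12–O6 together (opens ring B), and last C6–C7.
- **Enabling feature:** C7=C11 of ring B is tetrasubstituted, with C6 and C8 on C7, C12 and C13 on C11, and C12 cis to the oxygen-bearing C6. A net anti addition of a C8 carbanion and CO2 across a C7≡C11 alkyne held by a C6 alkoxide leaves exactly this pattern.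
- **Forward order:** the dienal C2–C6 is joined to the C7/C11/C13 alkyne, and ring B forms in one flask. C8 is raised to the aldehyde, and C9–C10–C1 enters as a propargyl unit so that one CH2 separates C8 from C10. C14 follows, then ring A by Suzuki–Miyaura closure, and the oxiranes last.
- **Stereochemistry:** C6 comes from asymmetric alkynylzinc addition and C8 from chiral-acid propargylboration. E-C4=C5 comes from the starting enynol and E-C1=C10 from syn carboalumination. C1, C10, C4 and C5 come from peracid attack on the outer faces of ring A.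

Key step: step 6

Assumption: the facial preferences quoted for the chiral catalysts of steps 4 and 9 are those they show with simple enals and aryl aldehydes; if either is reversed on these substrates, its mirror-image form is used and nothing else changes.

**Step 1**
Reactants: 1 propargyl alcohol
Product: 2 triisopropyl(prop-2-yn-1-yloxy)silane
Conditions: TIPSCl, imidazole, CH2Cl2, 0 °C to rt
Reagents that add atoms: triisopropylsilyl chloride, CC(C)[Si](Cl)(C(C)C)C(C)C
Why: Routine silyl ether formation on a primary alcohol; the bulky triisopropylsilyl group is chosen because its oxygen coordinates magnesium poorly and leaves reluctantly, which matters in step 6.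

**Step 2**
Reactants: 3 (E)-3-methylpent-2-en-4-yn-1-ol
Product: 4 (E)-3-methylpenta-2,4-dien-1-ol
Conditions: H2 (1 atm), Pd/CaCO3 poisoned with Pb(OAc)2, quinoline, EtOAc, 0 °C, stopped after one equivalent of H2
Reagents that add atoms: none
Why: Semihydrogenation over lead-poisoned palladium takes a terminal alkyne to the alkene and stops there, so the E-trisubstituted alkene (the future C4=C5) keeps its geometry and the new vinyl group supplies C2 and C3.

**Step 3**
Reactants: 4 (E)-3-methylpenta-2,4-dien-1-ol
Product: 5 (E)-3-methylpenta-2,4-dienal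
Conditions: MnO2, CH2Cl2, rt; filtered solution used directly
Reagents that add atoms: none
Why: MnO2 is a selective allylic oxidant that gives the enal without over-oxidation or E/Z scrambling, and the volatile product is carried on in solution.

**Step 4**
Reactants: 2 triisopropyl(prop-2-yn-1-yloxy)silane; 5 (E)-3-methylpenta-2,4-dienal
Product: 7 (4R,5E)-6-methyl-1-(triisopropylsilyloxy)octa-5,7-dien-2-yn-4-ol, via ethylzinc acetylide 6 (not isolated)
Conditions: 2, Et2Zn, Cy2NH (cat.), Et2O, rt; then (S)-1,1'-bi-2-naphthol (cat.), Ti(OiPr)4; then 5, rt; aq. NH4Cl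
Reagents that add atoms: none
Why: Binaphthol–titanium-catalysed asymmetric addition of an alkynylzinc to an enal (1,2-addition): the (S)-ligand should direct the alkynyl group of 6 to the Si face of 5 and thus set C6 as R, the spatial arrangement that is called 6S in the target once epoxidation raises the rank of C5 above C7.

**Step 5**
Reactants: 8 (chloromethyl)isopropoxydimethylsilane
Product: 9 [(isopropoxydimethylsilyl)methyl]magnesium chloride (THF solution, titrated)
Conditions: Mg turnings, THF, rt to 40 °C
Reagents that add atoms: magnesium, [Mg]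
Why: Ordinary Grignard formation from a primary α-silyl chloride; the branched isopropoxy group shields silicon from attack by the reagent.

**Step 6**
Reactants: 7 (4R,5E)-6-methyl-1-(triisopropylsilyloxy)octa-5,7-dien-2-yn-4-ol; 9 [(isopropoxydimethylsilyl)methyl]magnesium chloride; 10 carbon dioxide
Product: 13 (5R)-4-{[isopropoxy(dimethyl)silyl]methyl}-5-[(1E)-2-methylbuta-1,3-dienyl]-3-[(triisopropylsilyloxy)methyl]furan-2(5H)-one, via oxamagnesacycle 11 (not isolated), via hydroxy acid 12 (not isolated)
Conditions: 9 (3.5 equiv), CuI (15 mol %), THF, −10 to 20 °C; then dry CO2, −20 °C to rt; then aq. citric acid (pH 4), rt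
Reagents that add atoms: Grignard reagent 9, CC(C)O[Si](C)(C)C[Mg]Cl; carbon dioxide 10, O=C=O
Why: One equivalent of 9 deprotonates 7, and a silylmethylcopper species generated from CuI and further 9 then adds across C7≡C11 in a net anti sense, C8 bonding to the proximal carbon C7 and the metal ending on C11 as the five-membered oxamagnesacycle 11. The closest known reaction type is the copper-catalysed, hydroxyl-directed anti-carbomagnesiation of propargylic alcohols with carboxylative trapping to butenolides, for which (trialkylsilyl)methyl Grignard reagents are established nucleophiles. CO2 inserts into the C11–Mg bond with retention of alkene geometry, so in 12 the carboxyl carbon C12 stands cis to C6, and on acidification ring B closes by 5-exo-trig attack of O6 on C12 with loss of water. No stereocentre is created; C6 is retained because none of its bonds is broken, and the geometry of the tetrasubstituted C7=C11 alkene is dictated by the chelate. The step needs regioselectivity (secured by the single free hydroxyl group on C6, the C13 oxygen being capped), chemoselectivity (the 1,3-diene has no directing group and is inert to Grignard reagents) and persistence of the β-silyloxy alkenylmagnesium, which the bulky, weakly coordinating triisopropylsilyl ether, THF as donor solvent and a temperature not above 20 °C should secure against elimination to an allene.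

**Step 7**
Reactants: 13 silylmethyl butenolide (crude)
Product: 14 (5R)-4-(hydroxymethyl)-5-[(1E)-2-methylbuta-1,3-dienyl]-3-[(triisopropylsilyloxy)methyl]furan-2(5H)-one
Conditions: 30 % H2O2, KF, KHCO3, THF/MeOH, 0 °C to rt
Reagents that add atoms: hydrogen peroxide, OO
Why: Tamao–Fleming oxidation: hydroperoxide adds to the fluoride-activated alkoxysilane and C8 migrates from silicon to oxygen without allylic transposition, while the diene, the hindered electron-poor C7=C11 alkene and the silyl ether should be inert to buffered H2O2.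

**Step 8**
Reactants: 14 hydroxymethyl butenolide
Product: 15 (2R)-2-[(1E)-2-methylbuta-1,3-dienyl]-5-oxo-4-[(triisopropylsilyloxy)methyl]-2,5-dihydrofuran-3-carbaldehyde
Conditions: Dess–Martin periodinane, NaHCO3, CH2Cl2, 0 °C
Reagents that add atoms: none
Why: Dess–Martin oxidation converts the primary allylic alcohol into the aldehyde under buffered, essentially neutral conditions, so the acidic C6–H of ring B is not disturbed.

**Step 9**
Reactants: 15 C8 aldehyde; 16 allenylboronic acid pinacol ester
Product: 18 (5R)-4-[(1S)-1-hydroxybut-3-ynyl]-5-[(1E)-2-methylbuta-1,3-dienyl]-3-[(triisopropylsilyloxy)methyl]furan-2(5H)-one, via O-boryl ether 17 (not isolated)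
Conditions: 16, (S)-3,3'-bis(2,4,6-triisopropylphenyl)-1,1'-binaphthyl-2,2'-diyl hydrogen phosphate (cat.), 4 Å MS, toluene, −20 °C; aq. work-up
Reagents that add atoms: allenylboronic acid pinacol ester 16, C=C=CB1OC(C)(C)C(C)(C)O1
Why: Chiral-phosphoric-acid-catalysed propargylboration: the allenylboronate reacts through a closed six-membered SE2' transition state in which the (S)-acid should expose the Si face of the aldehyde, which sets C8 as S under catalyst control and brings in C9, C10 and C1 with only one CH2 between C8 and the alkyne.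

**Step 10**
Reactants: 18 homopropargylic alcohol
Product: 20 (5R)-4-[(1S,3E)-1-hydroxy-4-iodo-3-methylbut-3-enyl]-5-[(1E)-2-methylbuta-1,3-dienyl]-3-[(triisopropylsilyloxy)methyl]furan-2(5H)-one, via vinylalane 19 (not isolated)
Conditions: Me3Al, Cp2ZrCl2 (cat.), H2O (1 equiv), CH2Cl2, −30 °C; then I2, THF, −30 to 0 °C
Reagents that add atoms: trimethylaluminium, C[Al](C)C; iodine, II
Why: Negishi carboalumination: zirconium-catalysed syn addition of Me–Al puts the methyl group C14 on the internal carbon C10 and aluminium on C1, iodinolysis proceeds with retention to the E-iodoalkene, and the water-accelerated low-temperature variant should spare the lactone, the diene reacting far more slowly than a terminal alkyne.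

**Step 11**
Reactants: 20 iodoalkenyl alcohol; 21 tigloyl chloride
Product: 22 (1S,3E)-4-iodo-3-methyl-1-{(2R)-2-[(1E)-2-methylbuta-1,3-dienyl]-5-oxo-4-[(triisopropylsilyloxy)methyl]-2,5-dihydrofuran-3-yl}but-3-enyl (2E)-2-methylbut-2-enoate
Conditions: 21, pyridine, DMAP (cat.), CH2Cl2, 0 °C
Reagents that add atoms: tigloyl chloride 21, C/C=C(\C)C(=O)Cl
Why: DMAP-catalysed acylation of the secondary alcohol by the acid chloride leaves the C8–O bond intact (retention at C8), the E-configured tigloyl group is the thermodynamically stable isomer, and the weak base pyridine should not enolise ring B.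

**Step 12**
Reactants: 22 tiglate with diene and iodoalkene termini
Product: 24 (6R,8S)-8-tigloyloxy-13-(triisopropylsilyloxy)germacra-1(10)E,4E,7(11)-trien-12,6-olide, via B-alkyl-9-BBN borane 23 (not isolated)
Conditions: 9-BBN-H, THF, rt; then slow addition to PdCl2(dppf), AsPh3, Cs2CO3, DMF/THF/H2O, 1 mM, rt to 45 °C
Reagents that add atoms: none
Why: Hydroboration followed by intramolecular B-alkyl Suzuki–Miyaura coupling: 9-BBN-H adds only to the monosubstituted terminus of the diene with boron on C2, and after oxidative addition of zerovalent palladium into the C1–I bond the C1–C2 bond forms with retention of the E geometry, a ring-closure type already known for medium carbocycles that contain an E-trisubstituted alkene.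

**Step 13**
Reactants: 24 silylated germacratrienolide
Product: 25 (6R,8S)-13-hydroxy-8-tigloyloxygermacra-1(10)E,4E,7(11)-trien-12,6-olide
Conditions: HF·pyridine, pyridine, THF, 0 °C to rt
Reagents that add atoms: none
Why: Fluoride cleavage of the primary silyl ether in a pyridine-buffered, slightly acidic medium avoids both the O8 to O13 acyl shift and the C6 enolisation that basic fluoride sources could trigger, and it precedes epoxidation because the oxiranes would not tolerate HF.

**Step 14**
Reactants: 25 13-hydroxy germacratrienolide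
Product: 27 (1R,4R,5R,6S,8S,10R)-1,10:4,5-diepoxy-13-hydroxy-8-tigloyloxygermacr-7(11)-en-12,6-olide, via 1,10-monoepoxide 26 (not isolated)
Conditions: mCPBA (2.5 equiv), NaHCO3, CH2Cl2, 0 °C to rt
Reagents that add atoms: 3-chloroperoxybenzoic acid, O=C(OO)c1cccc(Cl)c1
Why: Prilezhaev epoxidation: only the two electron-rich trisubstituted alkenes react (C7=C11 and the tiglate alkene are electron-poor), syn delivery to E-alkenes gives trans-oxiranes, and the peracid should attack the outer face of each alkene in the crown conformer of ring A, where allylic 1,3-strain between C15 and C6 keeps H6 in the C4=C5 plane, C7 inside and O6 outside, which leads to 4R,5R and, for the crossed C1=C10 bond with C14 on the same side as C15, to 1R,10R.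

**Compound list**

1 | propargyl alcohol | C#CCO | starting material
2 | triisopropyl(prop-2-yn-1-yloxy)silane | C#CCO[Si](C(C)C)(C(C)C)C(C)C | intermediate
3 | (E)-3-methylpent-2-en-4-yn-1-ol | C#C/C(C)=C/CO | starting material
4 | (E)-3-methylpenta-2,4-dien-1-ol | C=C/C(C)=C/CO | intermediate
5 | (E)-3-methylpenta-2,4-dienal | C=C/C(C)=C/C=O | intermediate
6 | ethyl[3-(triisopropylsilyloxy)prop-1-ynyl]zinc (ethylzinc acetylide) | CC[Zn]C#CCO[Si](C(C)C)(C(C)C)C(C)C | intermediate
7 | (4R,5E)-6-methyl-1-(triisopropylsilyloxy)octa-5,7-dien-2-yn-4-ol | C=C/C(C)=C/[C@@H](O)C#CCO[Si](C(C)C)(C(C)C)C(C)C | intermediate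
8 | (chloromethyl)isopropoxydimethylsilane | CC(C)O[Si](C)(C)CCl | starting material
9 | [(isopropoxydimethylsilyl)methyl]magnesium chloride | CC(C)O[Si](C)(C)C[Mg]Cl | intermediate
10 | carbon dioxide | O=C=O | starting material
11 | oxamagnesacycle (O6–Mg–C11 chelate, C8 silylmethyl on C7, C13 silyloxymethyl on C11, 6R) | C=C/C(C)=C/[C@H]1O[Mg]C(CO[Si](C(C)C)(C(C)C)C(C)C)=C1C[Si](C)(C)OC(C)C | intermediate
12 | (2E,4R,5E)-4-hydroxy-3-{[isopropoxy(dimethyl)silyl]methyl}-6-methyl-2-[(triisopropylsilyloxy)methyl]octa-2,5,7-trienoic acid | C=C/C(C)=C/[C@@H](O)/C(C[Si](C)(C)OC(C)C)=C(/CO[Si](C(C)C)(C(C)C)C(C)C)C(=O)O | intermediate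
13 | (5R)-4-{[isopropoxy(dimethyl)silyl]methyl}-5-[(1E)-2-methylbuta-1,3-dienyl]-3-[(triisopropylsilyloxy)methyl]furan-2(5H)-one | C=C/C(C)=C/[C@H]1OC(=O)C(CO[Si](C(C)C)(C(C)C)C(C)C)=C1C[Si](C)(C)OC(C)C | intermediate
14 | (5R)-4-(hydroxymethyl)-5-[(1E)-2-methylbuta-1,3-dienyl]-3-[(triisopropylsilyloxy)methyl]furan-2(5H)-one | C=C/C(C)=C/[C@H]1OC(=O)C(CO[Si](C(C)C)(C(C)C)C(C)C)=C1CO | intermediate
15 | (2R)-2-[(1E)-2-methylbuta-1,3-dienyl]-5-oxo-4-[(triisopropylsilyloxy)methyl]-2,5-dihydrofuran-3-carbaldehyde | C=C/C(C)=C/[C@H]1OC(=O)C(CO[Si](C(C)C)(C(C)C)C(C)C)=C1C=O | intermediate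
16 | allenylboronic acid pinacol ester | C=C=CB1OC(C)(C)C(C)(C)O1 | starting material
17 | O-pinacolboryl ether of 18 | C=C/C(C)=C/[C@H]1OC(=O)C(CO[Si](C(C)C)(C(C)C)C(C)C)=C1[C@@H](OB2OC(C)(C)C(C)(C)O2)CC#C | intermediate
18 | (5R)-4-[(1S)-1-hydroxybut-3-ynyl]-5-[(1E)-2-methylbuta-1,3-dienyl]-3-[(triisopropylsilyloxy)methyl]furan-2(5H)-one | C=C/C(C)=C/[C@H]1OC(=O)C(CO[Si](C(C)C)(C(C)C)C(C)C)=C1[C@@H](O)CC#C | intermediate
19 | (E)-vinylalane, O8-dimethylaluminium alkoxide | C=C/C(C)=C/[C@H]1OC(=O)C(CO[Si](C(C)C)(C(C)C)C(C)C)=C1[C@@H](O[Al](C)C)C/C(C)=C/[Al](C)C | intermediate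
20 | (5R)-4-[(1S,3E)-1-hydroxy-4-iodo-3-methylbut-3-enyl]-5-[(1E)-2-methylbuta-1,3-dienyl]-3-[(triisopropylsilyloxy)methyl]furan-2(5H)-one | C=C/C(C)=C/[C@H]1OC(=O)C(CO[Si](C(C)C)(C(C)C)C(C)C)=C1[C@@H](O)C/C(C)=C/I | intermediate
21 | tigloyl chloride, (E)-2-methylbut-2-enoyl chloride | C/C=C(\C)C(=O)Cl | starting material
22 | O8-tiglate of 20 | C=C/C(C)=C/[C@H]1OC(=O)C(CO[Si](C(C)C)(C(C)C)C(C)C)=C1[C@@H](OC(=O)/C(C)=C/C)C/C(C)=C/I | intermediate
23 | B-alkyl-9-BBN borane (boron on C2) | C1CC2CCCC(C1)B2CC/C(C)=C/[C@H]3OC(=O)C(CO[Si](C(C)C)(C(C)C)C(C)C)=C3[C@@H](OC(=O)/C(C)=C/C)C/C(C)=C/I | intermediate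
24 | (6R,8S)-8-tigloyloxy-13-(triisopropylsilyloxy)germacra-1(10)E,4E,7(11)-trien-12,6-olide | C/C=C(\C)C(=O)O[C@H]1C/C(C)=C/CC/C(C)=C/[C@H]2OC(=O)C(CO[Si](C(C)C)(C(C)C)C(C)C)=C12 | intermediate
25 | (6R,8S)-13-hydroxy-8-tigloyloxygermacra-1(10)E,4E,7(11)-trien-12,6-olide | C/C=C(\C)C(=O)O[C@H]1C/C(C)=C/CC/C(C)=C/[C@H]2OC(=O)C(CO)=C12 | intermediate
26 | (1R,10R)-1,10-epoxide of 25 | C/C=C(\C)C(=O)O[C@H]1C[C@@]2(C)O[C@@H]2CC/C(C)=C/[C@H]2OC(=O)C(CO)=C12 | intermediate
27 | CNP0111480.1, (1R,4R,5R,6S,8S,10R)-1,10:4,5-diepoxy-13-hydroxy-8-tigloyloxygermacr-7(11)-en-12,6-olide | C/C=C(\C)C(=O)O[C@H]1C[C@@]2(C)O[C@@H]2CC[C@@]2(C)O[C@@H]2[C@H]2OC(=O)C(CO)=C12 | target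

**Step count**

- Total steps: 14.
- Longest linear sequence: 12 steps, from 3 to 27 (steps 2, 3, 4 and 6 to 14).

**Steps most likely to fail**

**Step 12.**
- What may go wrong: closure of the strained ring A may be outrun by intermolecular coupling, by protodeboronation or by β-hydride elimination of the alkylpalladium intermediate. The aqueous carbonate may also slowly erode C6 through enolisation of ring B.
- Fallback: it sets out from 22 and replaces the borate/base manifold by a neutral organozinc reagent made from a discrete halide.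
  - Hydroboration to 23 as before, but with oxidative work-up (NaBO3), should give the C2 primary alcohol F1.
  - An Appel reaction (I2, PPh3, imidazole) should give the C2 primary iodide F2.
  - Zinc dust with LiCl in THF should insert only into the sp3 C–I bond to give the C2 alkylzinc iodide F3.
  - Slow addition of F3 to Pd2(dba)3 and tri(2-furyl)phosphine is an intramolecular Negishi coupling of a homoallylic zinc reagent with an E-iodoalkene, the classical entry to 1,5-dienes. It comes back to the route at 24.

**Step 6.**
- What may go wrong: the alkenylmetal carries the C13 oxygen in the β position, so loss of silyloxide with allene formation may compete. Addition of the silylmethyl reagent to an internal alkyne may also be slow.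
- Fallback: it sets out from 5 and 9 and removes any β leaving group by bringing C12 in with the alkyne and C13 afterwards.
  - Asymmetric alkynylation of 5 with methyl propiolate under the conditions of step 4 should give the hydroxy ynoate F4.
  - Syn conjugate addition of the silylmethylcopper reagent from 9 and CuI (THF, −78 °C), an iodine quench and spontaneous lactonisation should give the 3-iodobutenolide F5.
  - Stille coupling with (tributylstannyl)methanol (Pd(PPh3)4, dioxane, 80 °C) should give the 3-(hydroxymethyl)butenolide F6.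
  - Silylation (TIPSCl, imidazole) comes back to the route at 13.

**Step 7.**
- What may go wrong: the C8–Si bond is vinylogously α to the lactone carbonyl. Fluoride or hydroperoxide may therefore expel the extended enolate (protodesilylation) faster than C8 migrates to oxygen.
- Fallback: it sets out from 7 and 9 and oxidises silicon before any carbonyl group is in conjugation.
  - Carbomagnesiation as in step 6 to 11, quenched with I2 instead of CO2, should give the iodoalkene F7, an ordinary allylsilane.
  - Tamao–Fleming oxidation of F7 should give the iododiol F8.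
  - Carbonylative lactonisation (PdCl2(PPh3)2, CO at 1 atm, K2CO3, DMF) comes back to the route at 14, because only the C6 hydroxyl group stands cis to the acylpalladium.

**Further compounds**

F1 | step 12 | C2 primary alcohol | OCC/C(C)=C/[C@H]1OC(=O)C(CO[Si](C(C)C)(C(C)C)C(C)C)=C1[C@@H](OC(=O)/C(C)=C/C)C/C(C)=C/I
F2 | step 12 | C2 primary iodide | ICC/C(C)=C/[C@H]1OC(=O)C(CO[Si](C(C)C)(C(C)C)C(C)C)=C1[C@@H](OC(=O)/C(C)=C/C)C/C(C)=C/I
F3 | step 12 | C2 alkylzinc iodide | I[Zn]CC/C(C)=C/[C@H]1OC(=O)C(CO[Si](C(C)C)(C(C)C)C(C)C)=C1[C@@H](OC(=O)/C(C)=C/C)C/C(C)=C/I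
F4 | step 6 | hydroxy ynoate (methyl (4R,5E)-4-hydroxy-6-methylocta-5,7-dien-2-ynoate) | C=C/C(C)=C/[C@@H](O)C#CC(=O)OC
F5 | step 6 | 3-iodobutenolide | C=C/C(C)=C/[C@H]1OC(=O)C(I)=C1C[Si](C)(C)OC(C)C
F6 | step 6 | 3-(hydroxymethyl)butenolide | C=C/C(C)=C/[C@H]1OC(=O)C(CO)=C1C[Si](C)(C)OC(C)C
F7 | step 7 | iodoalkene | C=C/C(C)=C/[C@@H](O)/C(C[Si](C)(C)OC(C)C)=C(/CO[Si](C(C)C)(C(C)C)C(C)C)I
F8 | step 7 | iododiol | C=C/C(C)=C/[C@@H](O)/C(CO)=C(/CO[Si](C(C)C)(C(C)C)C(C)C)I
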